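Numbering used: C1 = carboxyl carbon, C2 = its CH2, C3(Me) and C5(Me) = dioxolane carbons with C4 between them, O1 on C3, O2 on C5, C6–C15 = side chain (C7 bears the methyl, C10=C11 and C14=C15–Ph are the alkenes).
Cuts: C10=C11 (Julia–Kocienski, leaving a C10 aldehyde), then the dioxolane at C4–C5 and O1–C3 in one (3+2) event, after the C1 carboxyl and the C10 oxygen have been joined as an ester.
Enabling feature: C3 carries Me and CH2CO2H and sits 1,3 to the peroxy carbon C5, so it is the Markovnikov cation of a 3-methylbut-3-enoate attacked by a C5 peroxycarbenium ion. The cis arms on C3 and C5 end in C1 and C10, so an eight-atom ester bridge can tie them across the five-membered ring.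
Forward: (R)-citronellal → C5–C10 keto ester carrying the tethered alkene → silyl peroxyketal → SnCl4: 11-membered ring (C4–C5), then dioxolane (O1–C3) → lactone methanolysis → C10 aldehyde → olefination with the C11–C15 sulfone → saponification.
Stereochemistry: C7 is bought; C3/C5 cis is enforced by the bridge and their sense is relayed from C7 across the macrocycle; C14=C15 E comes from a Johnson–Claisen chair, C10=C11 E from the Julia–Kocienski reaction.

Key step: step 7

Assumption: the fully substituted dialkyl peroxide (no hydrogen on either oxygen-bearing carbon) is taken to tolerate K2CO3/MeOH, cold KN(SiMe3)2 and LiOH, as such peroxides generally do.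

Step 1
Reactants: 1 (R)-citronellal
Product: 2 (4R)-4,8-dimethylnon-7-en-2-ol (both C2 epimers)
Conditions: MeMgBr, Et2O, 0 °C; aq NH4Cl
Reagents that add atoms: methylmagnesium bromide, C[Mg]Br
Why: Grignard addition to the aldehyde installs the carbon that becomes the C5 methyl; the new carbinol centre is formed without control and is erased in step 4, and the bought stereocentre (later C7) is β to the carbonyl and untouched.

Step 2
Reactants: 2 (4R)-4,8-dimethylnon-7-en-2-ol
Product: 4 (4R)-4-methylheptane-1,6-diol, via secondary ozonide 3 (not isolated)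
Conditions: O3, CH2Cl2, −78 °C; then NaBH4, MeOH, −78 °C → rt
Reagents that add atoms: ozone, [O-][O+]=O
Why: Ozonolysis of the trisubstituted alkene and NaBH4 reduction of the ozonide should give the primary alcohol at the future C10, and this removes the only π-nucleophile that could intercept the later C5 cation in a six-membered ring closure.

Step 3
Reactants: 4 (4R)-4-methylheptane-1,6-diol, 5 3-methylbut-3-enoic acid
Product: 6 (4R)-6-hydroxy-4-methylheptyl 3-methylbut-3-enoate (both C6 epimers)
Conditions: 5 (1.05 equiv), PPh3, DIAD, THF, −20 → 0 °C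
Reagents that add atoms: none
Why: In the Mitsunobu esterification the primary alkoxyphosphonium ion forms and is displaced by the carboxylate far faster than the secondary one, so only the primary carbinol carbon (future C10) is esterified, and the neutral conditions should keep the β,γ-double bond out of conjugation.

Step 4
Reactants: 6 (4R)-6-hydroxy-4-methylheptyl 3-methylbut-3-enoate
Product: 7 (4R)-4-methyl-6-oxoheptyl 3-methylbut-3-enoate
Conditions: Dess–Martin periodinane, NaHCO3, CH2Cl2, rt
Reagents that add atoms: none
Why: Dess–Martin oxidation converts the secondary alcohol into the methyl ketone under buffered conditions that leave the ester and the 1,1-disubstituted alkene alone, and it removes the carbinol stereo mixture.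

Step 5
Reactants: 7 (4R)-4-methyl-6-oxoheptyl 3-methylbut-3-enoate
Product: 8 (4R)-6-hydroperoxy-6-methoxy-4-methylheptyl 3-methylbut-3-enoate (both C6 epimers)
Conditions: urea·H2O2, Sc(OTf)3 (10 mol %), MeOH, 0 °C → rt
Reagents that add atoms: hydrogen peroxide (as its urea adduct), OO; methanol, CO
Why: Lewis acid-catalysed condensation of a ketone with hydrogen peroxide in methanol is a known route to α-methoxy hydroperoxides (hydroperoxy ketals), and the new ketal centre needs no control because it becomes planar in step 7.

Step 6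
Reactants: 8 (4R)-6-hydroperoxy-6-methoxy-4-methylheptyl 3-methylbut-3-enoate
Product: 9 (4R)-6-methoxy-4-methyl-6-(triethylsilylperoxy)heptyl 3-methylbut-3-enoate
Conditions: Et3SiCl, imidazole, DMF, 0 °C
Reagents that add atoms: chlorotriethylsilane, CC[Si](Cl)(CC)CC
Why: Silylation of the hydroperoxide gives the triethylsilyl peroxyketal, the established precursor of a peroxycarbenium ion, without touching the ester.

Step 7
Reactants: 9 (4R)-6-methoxy-4-methyl-6-(triethylsilylperoxy)heptyl 3-methylbut-3-enoate
Product: 12 (1R,8R,10R)-1,8,10-trimethyl-4,11,12-trioxabicyclo[8.2.1]tridecan-3-one (the cis-3,5-dimethyl-1,2-dioxolane bridged from C3 to C5 by the 11-membered lactone), via peroxycarbenium ion 10 (not isolated), via macrocyclic tertiary cation 11 (not isolated)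
Conditions: SnCl4 (1.5 equiv), CH2Cl2, −78 → −40 °C, 9 added by syringe pump over several hours (final 1 mM); aq NaHCO3
Reagents that add atoms: none
Why: Proposed new method: SnCl4 removes the methoxide of 9 to give peroxycarbenium ion 10, the terminal carbon (C4) of the tethered 1,1-disubstituted alkene attacks C5 to give the tertiary C3 cation 11, and the silylated peroxy oxygen then captures C3 with loss of Et3Si+ (as Et3SiCl), so that the C4–C5 and O1–C3 bonds arise in one stepwise (3+2) annulation. The closest known reaction type is the intermolecular SnCl4-mediated annulation of ketone-derived triethylsilyl peroxyketals with alkenes to 1,2-dioxolanes, and Prins-type macrocyclisations of oxocarbenium ions show that such cations can close large rings; new here is the intramolecular version through an ester tether. The 11-membered ring closes by attack on the exocyclic C5=O+ bond (11-exo with respect to the electrophile, Markovnikov with respect to the alkene), and the five-membered ring closes by transannular collapse of the peroxy oxygen onto the free cation, a 1,3-capture outside Baldwin's rules. C5 is set in the C–C bond formation and C3 in the O–C bond formation: their cis relationship (both methyl groups on one face) is enforced because the eight-atom bridge C6–C7–C8–C9–C10–O–C1–C2 can span only cis positions of the five-membered ring without prohibitive strain, and their sense relative to C7 should be relayed through the macrocycle, the C7 methyl lying anti to the C5 methyl and syn to the smaller peroxy oxygen so that no syn-pentane methyl/methyl contact arises along C5–C6–C7, which is the (3R,5R,7R) arrangement. The step needs ring closure to outrun oligomerisation and proton loss from 11, which slow addition at high dilution, low temperature and the 1,3 placement of the internal peroxy nucleophile should secure, and it needs no competing π-nucleophile, which is why the side-chain alkenes are introduced only later.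

Step 8
Reactants: 12 (1R,8R,10R)-1,8,10-trimethyl-4,11,12-trioxabicyclo[8.2.1]tridecan-3-one
Product: 13 methyl 2-[(3R,5R)-5-[(2R)-5-hydroxy-2-methylpentyl]-3,5-dimethyl-1,2-dioxolan-3-yl]acetate
Conditions: K2CO3 (0.3 equiv), MeOH, 0 °C → rt
Reagents that add atoms: methanol, CO
Why: Methoxide-mediated transesterification opens the strained 11-membered lactone to the C1 methyl ester and the free C10 alcohol, and the dioxolane should survive because neither oxygen-bearing carbon carries a hydrogen for base-induced peroxide fragmentation.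

Step 9
Reactants: 13 methyl 2-[(3R,5R)-5-[(2R)-5-hydroxy-2-methylpentyl]-3,5-dimethyl-1,2-dioxolan-3-yl]acetate
Product: 14 methyl 2-[(3R,5R)-3,5-dimethyl-5-[(2R)-2-methyl-5-oxopentyl]-1,2-dioxolan-3-yl]acetate
Conditions: Dess–Martin periodinane, NaHCO3, CH2Cl2, 0 °C → rt
Reagents that add atoms: none
Why: Dess–Martin oxidation of the primary alcohol under buffered, non-reducing conditions should give the aldehyde without affecting the peroxide or the ester.

Step 10
Reactants: 15 1-phenylprop-2-en-1-ol (racemic), 16 triethyl orthoacetate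
Product: 18 ethyl (4E)-5-phenylpent-4-enoate, via mixed ketene acetal 17 (not isolated)
Conditions: EtCO2H (cat.), neat, 140 °C, ethanol distilled off
Reagents that add atoms: none
Why: Johnson–Claisen rearrangement: the orthoester exchanges with the allylic alcohol, loses ethanol to the ketene acetal and rearranges through a chair transition state with the phenyl group equatorial, which should give the E alkene (C14=C15).

Step 11
Reactants: 18 ethyl (4E)-5-phenylpent-4-enoate
Product: 19 (4E)-5-phenylpent-4-en-1-ol
Conditions: LiAlH4, THF, 0 °C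
Reagents that add atoms: none
Why: LiAlH4 reduces the ester to the primary alcohol and does not touch the isolated styrene-type double bond.

Step 12
Reactants: 19 (4E)-5-phenylpent-4-en-1-ol, 20 1-phenyl-1H-tetrazole-5-thiol
Product: 21 1-phenyl-5-{[(4E)-5-phenylpent-4-en-1-yl]sulfanyl}-1H-tetrazole
Conditions: PPh3, DIAD, THF, 0 °C → rt
Reagents that add atoms: none
Why: Mitsunobu thioetherification of the primary alcohol with the acidic tetrazolethiol gives the sulfide with no change at the alkene.

Step 13
Reactants: 21 1-phenyl-5-{[(4E)-5-phenylpent-4-en-1-yl]sulfanyl}-1H-tetrazole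
Product: 22 1-phenyl-5-{[(4E)-5-phenylpent-4-en-1-yl]sulfonyl}-1H-tetrazole
Conditions: (NH4)6Mo7O24·4H2O (10 mol %), 30% H2O2, EtOH, 0 °C → rt
Reagents that add atoms: hydrogen peroxide, OO
Why: (NH4)6Mo7O24-catalysed oxidation with hydrogen peroxide takes the sulfide to the sulfone and is known to spare unactivated and styrene-type alkenes at room temperature.

Step 14
Reactants: 14 methyl 2-[(3R,5R)-3,5-dimethyl-5-[(2R)-2-methyl-5-oxopentyl]-1,2-dioxolan-3-yl]acetate, 22 1-phenyl-5-{[(4E)-5-phenylpent-4-en-1-yl]sulfonyl}-1H-tetrazole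
Product: 24 methyl 2-[(3R,5R)-3,5-dimethyl-5-[(2R,5E,9E)-2-methyl-10-phenyldeca-5,9-dien-1-yl]-1,2-dioxolan-3-yl]acetate, via potassium alkoxide adduct 23 (not isolated)
Conditions: 22 (1.3 equiv), KN(SiMe3)2, DME, −60 °C; then 14, −60 °C → rt; aq NH4Cl
Reagents that add atoms: none
Why: Julia–Kocienski olefination: the premetalated 1-phenyltetrazolyl sulfone adds to the aldehyde faster than it can attack the methyl ester, and Smiles rearrangement followed by anti elimination of SO2 and the tetrazolone gives the C10=C11 alkene, the potassium counter-ion in DME favouring the E isomer.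

Step 15
Reactants: 24 methyl 2-[(3R,5R)-3,5-dimethyl-5-[(2R,5E,9E)-2-methyl-10-phenyldeca-5,9-dien-1-yl]-1,2-dioxolan-3-yl]acetate
Product: 25 2-[(3R,5R)-3,5-dimethyl-5-[(2R,5E,9E)-2-methyl-10-phenyldeca-5,9-dien-1-yl]-1,2-dioxolan-3-yl]acetic acid (target)
Conditions: LiOH·H2O, THF/MeOH/H2O, 0 °C → rt; then 1 M HCl to pH 3
Reagents that add atoms: lithium hydroxide, [Li+].[OH-]
Why: Saponification of the methyl ester and mild acidification should give the acid; no stereocentre can epimerise because C3 and C5 are quaternary and C7 is remote from any acidifying group.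

Compound list
1 | (R)-citronellal, (3R)-3,7-dimethyloct-6-enal | C[C@H](CCC=C(C)C)CC=O | starting material
2 | (4R)-4,8-dimethylnon-7-en-2-ol (both C2 epimers) | CC(O)C[C@H](C)CCC=C(C)C | intermediate
3 | (4R)-6-(5,5-dimethyl-1,2,4-trioxolan-3-yl)-4-methylhexan-2-ol (secondary ozonide) | CC(O)C[C@H](C)CCC1OOC(C)(C)O1 | intermediate (not isolated)
4 | (4R)-4-methylheptane-1,6-diol (both C6 epimers) | CC(O)C[C@H](C)CCCO | intermediate
5 | 3-methylbut-3-enoic acid | C=C(C)CC(=O)O | starting material
6 | (4R)-6-hydroxy-4-methylheptyl 3-methylbut-3-enoate | CC(O)C[C@H](C)CCCOC(=O)CC(C)=C | intermediate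
7 | (4R)-4-methyl-6-oxoheptyl 3-methylbut-3-enoate | CC(=O)C[C@H](C)CCCOC(=O)CC(C)=C | intermediate
8 | (4R)-6-hydroperoxy-6-methoxy-4-methylheptyl 3-methylbut-3-enoate | COC(C)(OO)C[C@H](C)CCCOC(=O)CC(C)=C | intermediate
9 | (4R)-6-methoxy-4-methyl-6-(triethylsilylperoxy)heptyl 3-methylbut-3-enoate | COC(C)(OO[Si](CC)(CC)CC)C[C@H](C)CCCOC(=O)CC(C)=C | intermediate
10 | peroxycarbenium ion at C5 of the open-chain ester (methoxytetrachlorostannate ion pair) | CC(=[O+]O[Si](CC)(CC)CC)C[C@H](C)CCCOC(=O)CC(C)=C.CO[Sn-](Cl)(Cl)(Cl)Cl | intermediate (not isolated)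
11 | 11-membered lactone bearing the tertiary C3 cation and the C5 triethylsilylperoxy group (methoxytetrachlorostannate ion pair) | C[C+]1CC(=O)OCCC[C@@H](C)C[C@@](C)(OO[Si](CC)(CC)CC)C1.CO[Sn-](Cl)(Cl)(Cl)Cl | intermediate (not isolated)
12 | (1R,8R,10R)-1,8,10-trimethyl-4,11,12-trioxabicyclo[8.2.1]tridecan-3-one | C[C@@H]1CCCOC(=O)C[C@@]2(C)C[C@@](C)(C1)OO2 | intermediate
13 | methyl 2-[(3R,5R)-5-[(2R)-5-hydroxy-2-methylpentyl]-3,5-dimethyl-1,2-dioxolan-3-yl]acetate | C[C@H](CCCO)C[C@]1(C)C[C@](C)(CC(=O)OC)OO1 | intermediate
14 | methyl 2-[(3R,5R)-3,5-dimethyl-5-[(2R)-2-methyl-5-oxopentyl]-1,2-dioxolan-3-yl]acetate | C[C@H](CCC=O)C[C@]1(C)C[C@](C)(CC(=O)OC)OO1 | intermediate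
15 | 1-phenylprop-2-en-1-ol (racemic) | C=CC(O)c1ccccc1 | starting material
16 | triethyl orthoacetate | CC(OCC)(OCC)OCC | starting material
17 | 1-ethoxyvinyl 1-phenylallyl ether (mixed ketene acetal) | C=C(OCC)OC(C=C)c1ccccc1 | intermediate (not isolated)
18 | ethyl (4E)-5-phenylpent-4-enoate | CCOC(=O)CC/C=C/c1ccccc1 | intermediate
19 | (4E)-5-phenylpent-4-en-1-ol | OCCC/C=C/c1ccccc1 | intermediate
20 | 1-phenyl-1H-tetrazole-5-thiol | SC1=NN=NN1c1ccccc1 | starting material
21 | 1-phenyl-5-{[(4E)-5-phenylpent-4-en-1-yl]sulfanyl}-1H-tetrazole | c1ccccc1/C=C/CCCSC1=NN=NN1c1ccccc1 | intermediate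
22 | 1-phenyl-5-{[(4E)-5-phenylpent-4-en-1-yl]sulfonyl}-1H-tetrazole | c1ccccc1/C=C/CCCS(=O)(=O)C1=NN=NN1c1ccccc1 | intermediate
23 | potassium β-alkoxy sulfone adduct of 14 and metalated 22 (C10 alkoxide, C11 sulfonyl; configuration at both open) | C[C@H](CCC([O-])C(CC/C=C/c1ccccc1)S(=O)(=O)C1=NN=NN1c1ccccc1)C[C@]1(C)C[C@](C)(CC(=O)OC)OO1.[K+] | intermediate (not isolated)
24 | methyl 2-[(3R,5R)-3,5-dimethyl-5-[(2R,5E,9E)-2-methyl-10-phenyldeca-5,9-dien-1-yl]-1,2-dioxolan-3-yl]acetate | C[C@H](CC/C=C/CC/C=C/c1ccccc1)C[C@]1(C)C[C@](C)(CC(=O)OC)OO1 | intermediate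
25 | 2-[(3R,5R)-3,5-dimethyl-5-[(2R,5E,9E)-2-methyl-10-phenyldeca-5,9-dien-1-yl]-1,2-dioxolan-3-yl]acetic acid | C[C@H](CC/C=C/CC/C=C/c1ccccc1)C[C@]1(C)C[C@](C)(CC(=O)O)OO1 | target

Total step count: 15.
Longest linear sequence: 11 steps (steps 1–9, 14 and 15); steps 10–13 make the sulfone branch.

Steps most likely to fail

Step 7. Oligomerisation may outrun closure of the 11-membered ring, cation 11 may lose a proton instead of being captured by the peroxy oxygen, and the facial bias relayed from C7 may be too small, which would leave the (3S,5S,7R) cis isomer to be separated. The fallback is the known intermolecular annulation; it sets out from 4 and comes back at 13. The primary hydroxyl of 4 would be acetylated selectively (AcCl, 2,4,6-collidine, CH2Cl2, −78 °C) to (4R)-6-hydroxy-4-methylheptyl acetate F1. Dess–Martin oxidation would give (4R)-4-methyl-6-oxoheptyl acetate F2, and urea·H2O2 with Sc(OTf)3 in MeOH would give (4R)-6-hydroperoxy-6-methoxy-4-methylheptyl acetate F3. Et3SiCl and imidazole would give (4R)-6-methoxy-4-methyl-6-(triethylsilylperoxy)heptyl acetate F4. SnCl4 in CH2Cl2 at −78 °C with excess purchased methyl 3-methylbut-3-enoate (C=C(C)CC(=O)OC) would then give methyl 2-[(3R,5R)-5-[(2R)-5-(acetyloxy)-2-methylpentyl]-3,5-dimethyl-1,2-dioxolan-3-yl]acetate F5. Without the tether, control at C3 and C5 would be low, so the (3R,5R) isomer would have to be separated by preparative HPLC. K2CO3 in MeOH would remove the acetate and deliver 13.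

Step 5. The equilibrium between ketone, methoxy hydroperoxide and gem-dihydroperoxide may lie on the wrong side, or the tether ester may undergo acid-catalysed methanolysis during the long exposure. The fallback replaces the condensation by an irreversible addition to an enol ether; it sets out from 7 and comes back at 8. HC(OMe)3, MeOH and pyridinium p-toluenesulfonate would give (4R)-6,6-dimethoxy-4-methylheptyl 3-methylbut-3-enoate F6. Me3SiOTf and iPr2NEt in CH2Cl2 would eliminate methanol to (4R)-6-methoxy-4-methylhept-6-en-1-yl 3-methylbut-3-enoate F7 (its internal double-bond isomer converges to the same product). Anhydrous H2O2 in Et2O with catalytic pyridinium p-toluenesulfonate at 0 °C would add in the Markovnikov sense to give 8.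

Step 14. The E selectivity may erode, and the unbranched aldehyde 14 may enolise and self-condense or the β-peroxy ester may open under excess metalated sulfone. The fallback exchanges the roles of the partners so that the base meets the dioxolane fragment only under Barbier conditions; it sets out from 13 (and 19) and comes back at 24. Mitsunobu reaction of 13 with 20 would give methyl 2-[(3R,5R)-3,5-dimethyl-5-[(2R)-2-methyl-5-[(1-phenyl-1H-tetrazol-5-yl)sulfanyl]pentyl]-1,2-dioxolan-3-yl]acetate F8. (NH4)6Mo7O24·4H2O with H2O2 would give methyl 2-[(3R,5R)-3,5-dimethyl-5-[(2R)-2-methyl-5-[(1-phenyl-1H-tetrazol-5-yl)sulfonyl]pentyl]-1,2-dioxolan-3-yl]acetate F9. Dess–Martin oxidation of 19 would give (4E)-5-phenylpent-4-enal F10. KN(SiMe3)2 added to a mixture of F9 and F10 in DME at −60 °C would then give 24.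

Further compounds
F1 | step 7 | (4R)-6-hydroxy-4-methylheptyl acetate | CC(O)C[C@H](C)CCCOC(C)=O
F2 | step 7 | (4R)-4-methyl-6-oxoheptyl acetate | CC(=O)C[C@H](C)CCCOC(C)=O
F3 | step 7 | (4R)-6-hydroperoxy-6-methoxy-4-methylheptyl acetate | COC(C)(OO)C[C@H](C)CCCOC(C)=O
F4 | step 7 | (4R)-6-methoxy-4-methyl-6-(triethylsilylperoxy)heptyl acetate | COC(C)(OO[Si](CC)(CC)CC)C[C@H](C)CCCOC(C)=O
F5 | step 7 | methyl 2-[(3R,5R)-5-[(2R)-5-(acetyloxy)-2-methylpentyl]-3,5-dimethyl-1,2-dioxolan-3-yl]acetate | C[C@H](CCCOC(C)=O)C[C@]1(C)C[C@](C)(CC(=O)OC)OO1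
F6 | step 5 | (4R)-6,6-dimethoxy-4-methylheptyl 3-methylbut-3-enoate | COC(C)(OC)C[C@H](C)CCCOC(=O)CC(C)=C
F7 | step 5 | (4R)-6-methoxy-4-methylhept-6-en-1-yl 3-methylbut-3-enoate | COC(=C)C[C@H](C)CCCOC(=O)CC(C)=C
F8 | step 14 | methyl 2-[(3R,5R)-3,5-dimethyl-5-[(2R)-2-methyl-5-[(1-phenyl-1H-tetrazol-5-yl)sulfanyl]pentyl]-1,2-dioxolan-3-yl]acetate | C[C@H](CCCSC1=NN=NN1c1ccccc1)C[C@]1(C)C[C@](C)(CC(=O)OC)OO1
F9 | step 14 | methyl 2-[(3R,5R)-3,5-dimethyl-5-[(2R)-2-methyl-5-[(1-phenyl-1H-tetrazol-5-yl)sulfonyl]pentyl]-1,2-dioxolan-3-yl]acetate | C[C@H](CCCS(=O)(=O)C1=NN=NN1c1ccccc1)C[C@]1(C)C[C@](C)(CC(=O)OC)OO1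
F10 | step 14 | (4E)-5-phenylpent-4-enal | O=CCC/C=C/c1ccccc1
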